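Ring B of the drimane (C5–C6–C7–C8–C9–C10) is disconnected into β-cyclocitral, which supplies ring A with C6 as its formyl carbon on the C5=C10 alkene, and a chiral 2-methylallyl boronate supplying C7–C8(C12)–C9 with the arylmethyl group on C9. One flask unites them: allylboration, oxy-Cope shift and carbonyl-ene closure make the C6–C7 and C9–C10 bonds, the C10 quaternary centre, C9, C5 and the C8 exocyclic methylene, relaying chirality from one C–B stereocentre through a temporary C6 carbinol. The step exploits the 1,3-disposition of C7 and C9 about C8 and the quaternary C10 β to C6. The arene then becomes the epoxyquinol, which is acylated with a desymmetrised hydroxymethylglutarate.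

Key step: step 7

Remark: drimane numbering (C1–C12, C11 = benzylic CH2) is used for the terpenoid part, Ar = 5-methoxy-2-(triisopropylsilyloxy)-4-[(triisopropylsilyloxy)methyl]phenyl, and the (−)-sparteine deprotonation (pro-S hydrogen) and the esterase hydrolysis ((S)-half ester) are assumed to follow the sense known for simple analogues.

Step 1
Reactants: 1 5-hydroxy-2-methoxybenzaldehyde
Product: 2 4-bromo-5-hydroxy-2-methoxybenzaldehyde
Conditions: NBS, MeCN, 0 °C
Reagents that add atoms: N-bromosuccinimide, O=C1CCC(=O)N1Br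
Why: Electrophilic aromatic bromination directed ortho by the free phenol should go to C4, because the para position carries OMe and the other ortho position lies between OH and CHO.

Step 2
Reactants: 2 4-bromo-5-hydroxy-2-methoxybenzaldehyde
Product: 3 2-bromo-5-(hydroxymethyl)-4-methoxyphenol
Conditions: NaBH4, MeOH, 0 °C
Reagents that add atoms: none
Why: Borohydride reduction of the aldehyde should leave the aryl bromide and phenol untouched.

Step 3
Reactants: 3 2-bromo-5-(hydroxymethyl)-4-methoxyphenol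
Product: 4 [2-bromo-4-methoxy-5-(triisopropylsilyloxymethyl)phenoxy]triisopropylsilane (ArBr)
Conditions: TIPSCl, imidazole, DMF, rt
Reagents that add atoms: chlorotriisopropylsilane, CC(C)[Si](Cl)(C(C)C)C(C)C
Why: Imidazole-promoted silylation should protect phenol and primary alcohol as ethers that survive organolithiums and heat and fall together to fluoride.

Step 4
Reactants: 4 ArBr
Product: 5 2-Ar-ethan-1-ol
Conditions: n-BuLi, THF, −78 °C; then BF3·OEt2, oxirane, −78 °C
Reagents that add atoms: oxirane, C1CO1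
Why: Bromine–lithium exchange followed by BF3-assisted epoxide opening at −78 °C should give the arylethanol before the ortho-silyloxy aryllithium can undergo O-to-C silyl migration.

Step 5
Reactants: 5 2-Ar-ethan-1-ol
Product: 6 2-Ar-ethyl N,N-diisopropylcarbamate
Conditions: NaH, i-Pr2NCOCl, THF, reflux
Reagents that add atoms: N,N-diisopropylcarbamoyl chloride, CC(C)N(C(C)C)C(=O)Cl
Why: O-Carbamoylation installs the group that directs α-lithiation and later serves as the leaving group.

Step 6
Reactants: 6 2-Ar-ethyl N,N-diisopropylcarbamate; 7 2-isopropenyl-4,4,5,5-tetramethyl-1,3,2-dioxaborolane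
Product: 10 (R)-2-(1-Ar-3-methylbut-3-en-2-yl)-4,4,5,5-tetramethyl-1,3,2-dioxaborolane, via α-lithio carbamate 8 (not isolated), via lithium boronate complex 9 (not isolated)
Conditions: s-BuLi, (−)-sparteine, Et2O, −78 °C; 7; then MgBr2·OEt2, −78 °C to reflux
Reagents that add atoms: none
Why: Sparteine-mediated enantioselective α-deprotonation, borylation with retention and stereospecific 1,2-metallate rearrangement (inversion at carbon, carbamate as leaving group) should set the C9–B stereocentre as R (lithiation–borylation).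

Step 7
Reactants: 10 (R)-2-(1-Ar-3-methylbut-3-en-2-yl)-4,4,5,5-tetramethyl-1,3,2-dioxaborolane; 11 β-cyclocitral
Product: 16 11-Ar-drim-8(12)-en-6β-ol (5α-H, 9α-H, 10β-CH3), via borinic ester 12 (not isolated), via O-borinate 13 (not isolated), via dienol 14 (not isolated), via seco-aldehyde 15 (not isolated)
Conditions: n-BuLi, THF, −78 °C; (CF3CO)2O; 11, −78 °C to rt; MeN(CH2CH2OH)2; solvent exchange to toluene, i-Pr2NEt, 210 °C (sealed tube)
Reagents that add atoms: none
Why: Borinic ester 12 (from 10, n-BuLi and (CF3CO)2O) allylates 11 at its CH2 terminus (C7) through a closed chair transition state to give, after boron removal, (S,E)-dienol 14; at 210 °C the chair [3,3] oxy-Cope shift makes C9–C10 while spending the first C6–C7 bond as a temporary tether, the enol tautomerises to aldehyde 15, and a carbonyl-ene reaction of the C7=C8–C12H3 unit (joined through its central carbon C8) makes C6–C7 and the C8=C12 methylene. The closest known reaction types are the chirality-transferring allylboration with α-substituted allylboron reagents and the thermal tandem oxy-Cope/ene reaction of 1,5-dien-3-ols. Ring B is closed in the ene step as a six-membered ring, endo with respect to the C7=C8 alkene, through a chair-like transition state fused trans to ring A. The C–B stereocentre of 10 sets the transient C6 carbinol (equatorial α-substituent, E alkene), the oxy-Cope chair with equatorial oxygen and axial C10 methyl relays it to C9 (α-H) and C10 (β-CH3), C5 (α-H) is set by epimerisation of the aldehyde α-carbon to the equatorial formyl epimer before trans closure, and the C6 hydroxyl (axial, β) follows from the cyclic ene transition state and is removed later. The step needs E-selective allylboration (secured by the borinic ester), [3,3] shift faster than retro-ene cleavage of 14, and trans rather than cis ring fusion, which the equatorial preference of the formyl group and of the C9 side chain on ring A should secure.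

Step 8
Reactants: 16 11-Ar-drim-8(12)-en-6β-ol
Product: 17 O-(11-Ar-drim-8(12)-en-6β-yl) S-methyl dithiocarbonate
Conditions: NaH, CS2, THF, 0 °C to rt; then MeI
Reagents that add atoms: carbon disulfide, S=C=S; iodomethane, CI
Why: Xanthate formation (first half of the Barton–McCombie deoxygenation) should work even on the hindered alkoxide because CS2 is a small electrophile.

Step 9
Reactants: 17 O-(11-Ar-drim-8(12)-en-6β-yl) S-methyl dithiocarbonate
Product: 18 11-Ar-drim-8(12)-ene (5S,9S,10S)
Conditions: Bu3SnH, AIBN (cat.), toluene, 100 °C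
Reagents that add atoms: none
Why: Barton–McCombie radical deoxygenation should remove the C6 oxygen, the secondary C6 radical being trapped by Bu3SnH faster than it can rearrange through the homoallylic C8=C12 alkene.

Step 10
Reactants: 18 11-Ar-drim-8(12)-ene
Product: 19 2-[(5S,9S,10S)-drim-8(12)-en-11-yl]-5-(hydroxymethyl)-4-methoxyphenol
Conditions: Bu4NF, THF, rt
Reagents that add atoms: none
Why: Fluoride cleaves both silyl ethers without acid, which would cyclise the free phenol onto the C8=C12 alkene.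

Step 11
Reactants: 19 2-[drim-8(12)-en-11-yl]-5-(hydroxymethyl)-4-methoxyphenol
Product: 20 2-[drim-8(12)-en-11-yl]-5-(hydroxymethyl)-4,4-dimethoxycyclohexa-2,5-dien-1-one
Conditions: PhI(OAc)2, MeOH, 0 °C
Reagents that add atoms: methanol, CO
Why: Oxidative dearomatisation of a para-methoxyphenol in methanol should give the quinone monoketal with the ketal at the former OMe carbon, leaving the ketone next to the terpenyl-bearing carbon.

Step 12
Reactants: 20 2-[drim-8(12)-en-11-yl]-5-(hydroxymethyl)-4,4-dimethoxycyclohexa-2,5-dien-1-one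
Product: 21 (1S,6R)-1-[drim-8(12)-en-11-yl]-4-(hydroxymethyl)-5,5-dimethoxy-7-oxabicyclo[4.1.0]hept-3-en-2-one
Conditions: Ph3COOH, NaN(SiMe3)2, diisopropyl D-tartrate, toluene, −50 °C
Reagents that add atoms: trityl hydroperoxide, OOC(c1ccccc1)(c1ccccc1)c1ccccc1
Why: Tartrate-mediated nucleophilic (Weitz–Scheffer) epoxidation should attack only the dienone alkene C2=C3, whose β-carbon is unsubstituted, with the face chosen by the chiral tartrate–peroxide reagent and the electron-rich C8=C12 alkene left alone.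

Step 13
Reactants: 21 (1S,6R)-epoxy ketal
Product: 22 (1S,6R)-1-[drim-8(12)-en-11-yl]-4-(hydroxymethyl)-7-oxabicyclo[4.1.0]hept-3-ene-2,5-dione
Conditions: PPTS (cat.), acetone/H2O, rt
Reagents that add atoms: water, O
Why: Mild acid hydrolysis of the dimethyl ketal should unmask the second carbonyl without touching the epoxide or the exocyclic alkene.

Step 14
Reactants: 22 (1S,6R)-epoxyquinone
Product: 23 (1S,5R,6S)-1-[drim-8(12)-en-11-yl]-5-hydroxy-4-(hydroxymethyl)-7-oxabicyclo[4.1.0]hept-3-en-2-one
Conditions: i-Bu2AlH (2.5 equiv), THF, −78 °C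
Reagents that add atoms: none
Why: Chelation-controlled 1,2-reduction: the aluminium alkoxide formed at the primary hydroxyl should activate the adjacent C5 carbonyl, and hydride should arrive on the epoxide face (aluminium bound to the epoxide oxygen, opposite face blocked by the C1 substituent) to give the alcohol anti to the epoxide.

Step 15
Reactants: 24 dimethyl 3-hydroxy-3-methylpentanedioate
Product: 25 (S)-3-hydroxy-5-methoxy-3-methyl-5-oxopentanoic acid
Conditions: pig liver esterase, phosphate buffer pH 7.5, rt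
Reagents that add atoms: water, O
Why: Enzymatic desymmetrisation hydrolyses one enantiotopic ester group and stops at the anionic half ester.

Step 16
Reactants: 25 (S)-3-hydroxy-5-methoxy-3-methyl-5-oxopentanoic acid
Product: 26 1-tert-butyl 5-methyl (R)-3-hydroxy-3-methylpentanedioate
Conditions: Cl3CC(=NH)Ot-Bu, CH2Cl2/cyclohexane, rt
Reagents that add atoms: tert-butyl 2,2,2-trichloroacetimidate, CC(C)(C)OC(=N)C(Cl)(Cl)Cl
Why: Imidate tert-butylation of the carboxylic acid should spare the tertiary alcohol and differentiate the two arms sterically.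

Step 17
Reactants: 26 1-tert-butyl 5-methyl (R)-3-hydroxy-3-methylpentanedioate
Product: 27 1-tert-butyl 5-[2-(trimethylsilyl)ethyl] (R)-3-hydroxy-3-methylpentanedioate
Conditions: Me3SiCH2CH2OH, Ti(Oi-Pr)4 (cat.), 90 °C
Reagents that add atoms: 2-(trimethylsilyl)ethanol, C[Si](C)(C)CCO
Why: Titanate-mediated transesterification, favoured for β-hydroxy esters, should exchange only the methyl ester because the tert-butyl ester is too hindered.

Step 18
Reactants: 27 1-tert-butyl 5-[2-(trimethylsilyl)ethyl] (R)-3-hydroxy-3-methylpentanedioate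
Product: 28 (S)-3-hydroxy-3-methyl-5-oxo-5-[2-(trimethylsilyl)ethoxy]pentanoic acid
Conditions: CF3CO2H, CH2Cl2, 0 °C
Reagents that add atoms: none
Why: Acidolysis removes the tert-butyl ester as isobutene while the silylethyl ester should survive brief cold acid.

Step 19
Reactants: 23 (1S,5R,6S)-epoxyquinol diol; 28 (S)-3-hydroxy-3-methyl-5-oxo-5-[2-(trimethylsilyl)ethoxy]pentanoic acid
Product: 29 2-(trimethylsilyl)ethyl ester of target 30
Conditions: EDC·HCl, DMAP (cat.), CH2Cl2, −20 °C
Reagents that add atoms: none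
Why: Steglich esterification at low temperature should acylate the primary allylic hydroxyl in preference to the hindered secondary C5 hydroxyl and the tertiary hydroxyl of 28.

Step 20
Reactants: 29 2-(trimethylsilyl)ethyl ester of target 30
Product: 30 target (CNP0158101.2)
Conditions: Bu4NF, AcOH, THF, 0 °C
Reagents that add atoms: none
Why: Fluoride-induced β-elimination of the silylethyl ester under buffered conditions should free the acid without acyl migration or damage to the epoxyquinol.

Compound list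
1 | 5-hydroxy-2-methoxybenzaldehyde | COc1ccc(O)cc1C=O | starting material
2 | 4-bromo-5-hydroxy-2-methoxybenzaldehyde | COc1cc(Br)c(O)cc1C=O | intermediate
3 | 2-bromo-5-(hydroxymethyl)-4-methoxyphenol | COc1cc(Br)c(O)cc1CO | intermediate
4 | [2-bromo-4-methoxy-5-(triisopropylsilyloxymethyl)phenoxy]triisopropylsilane (ArBr) | COc1cc(Br)c(O[Si](C(C)C)(C(C)C)C(C)C)cc1CO[Si](C(C)C)(C(C)C)C(C)C | intermediate
5 | 2-Ar-ethan-1-ol | COc1cc(CCO)c(O[Si](C(C)C)(C(C)C)C(C)C)cc1CO[Si](C(C)C)(C(C)C)C(C)C | intermediate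
6 | 2-Ar-ethyl N,N-diisopropylcarbamate | COc1cc(CCOC(=O)N(C(C)C)C(C)C)c(O[Si](C(C)C)(C(C)C)C(C)C)cc1CO[Si](C(C)C)(C(C)C)C(C)C | intermediate
7 | 2-isopropenyl-4,4,5,5-tetramethyl-1,3,2-dioxaborolane | CC(=C)B1OC(C)(C)C(C)(C)O1 | starting material
8 | (S)-1-lithio-2-Ar-ethyl N,N-diisopropylcarbamate (sparteine complex) | [Li][C@@H](Cc1cc(OC)c(CO[Si](C(C)C)(C(C)C)C(C)C)cc1O[Si](C(C)C)(C(C)C)C(C)C)OC(=O)N(C(C)C)C(C)C | intermediate
9 | lithium (S)-boronate complex of 8 with 7 | C=C(C)[B-]1(OC(C)(C)C(C)(C)O1)[C@@H](Cc1cc(OC)c(CO[Si](C(C)C)(C(C)C)C(C)C)cc1O[Si](C(C)C)(C(C)C)C(C)C)OC(=O)N(C(C)C)C(C)C.[Li+] | intermediate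
10 | (R)-2-(1-Ar-3-methylbut-3-en-2-yl)-4,4,5,5-tetramethyl-1,3,2-dioxaborolane | C=C(C)[C@@H](Cc1cc(OC)c(CO[Si](C(C)C)(C(C)C)C(C)C)cc1O[Si](C(C)C)(C(C)C)C(C)C)B1OC(C)(C)C(C)(C)O1 | intermediate
11 | β-cyclocitral (2,6,6-trimethylcyclohex-1-ene-1-carbaldehyde) | CC1=C(C=O)C(C)(C)CCC1 | starting material
12 | butyl[(R)-1-Ar-3-methylbut-3-en-2-yl]borinic ester of pinacol mono(trifluoroacetate) | C=C(C)[C@@H](Cc1cc(OC)c(CO[Si](C(C)C)(C(C)C)C(C)C)cc1O[Si](C(C)C)(C(C)C)C(C)C)B(CCCC)OC(C)(C)C(C)(C)OC(=O)C(F)(F)F | intermediate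
13 | O-borinate of dienol 14 (butylboronic mixed ester) | CCCCB(O[C@@H](C/C(C)=C/Cc1cc(OC)c(CO[Si](C(C)C)(C(C)C)C(C)C)cc1O[Si](C(C)C)(C(C)C)C(C)C)C1=C(C)CCCC1(C)C)OC(C)(C)C(C)(C)OC(=O)C(F)(F)F | intermediate
14 | (1S,3E)-5-Ar-3-methyl-1-(2,6,6-trimethylcyclohex-1-en-1-yl)pent-3-en-1-ol | CC1=C([C@@H](O)C/C(C)=C/Cc2cc(OC)c(CO[Si](C(C)C)(C(C)C)C(C)C)cc2O[Si](C(C)C)(C(C)C)C(C)C)C(C)(C)CCC1 | intermediate
15 | (1S,2R)-2-[(2S)-1-Ar-3-methylbut-3-en-2-yl]-2,6,6-trimethylcyclohexane-1-carbaldehyde (6,7-seco-drimane aldehyde; 5α-H, 10β-CH3) | O=C[C@H]1C(C)(C)CCC[C@]1(C)[C@@H](Cc1cc(OC)c(CO[Si](C(C)C)(C(C)C)C(C)C)cc1O[Si](C(C)C)(C(C)C)C(C)C)C(C)=C | intermediate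
16 | 11-Ar-drim-8(12)-en-6β-ol (5α-H, 9α-H, 10β-CH3) | C=C1C[C@@H](O)[C@H]2C(C)(C)CCC[C@]2(C)[C@H]1Cc1cc(OC)c(CO[Si](C(C)C)(C(C)C)C(C)C)cc1O[Si](C(C)C)(C(C)C)C(C)C | intermediate
17 | O-(11-Ar-drim-8(12)-en-6β-yl) S-methyl dithiocarbonate | C=C1C[C@@H](OC(=S)SC)[C@H]2C(C)(C)CCC[C@]2(C)[C@H]1Cc1cc(OC)c(CO[Si](C(C)C)(C(C)C)C(C)C)cc1O[Si](C(C)C)(C(C)C)C(C)C | intermediate
18 | 11-Ar-drim-8(12)-ene (5S,9S,10S) | C=C1CC[C@H]2C(C)(C)CCC[C@]2(C)[C@H]1Cc1cc(OC)c(CO[Si](C(C)C)(C(C)C)C(C)C)cc1O[Si](C(C)C)(C(C)C)C(C)C | intermediate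
19 | 2-[(5S,9S,10S)-drim-8(12)-en-11-yl]-5-(hydroxymethyl)-4-methoxyphenol | C=C1CC[C@H]2C(C)(C)CCC[C@]2(C)[C@H]1Cc1cc(OC)c(CO)cc1O | intermediate
20 | 2-[(5S,9S,10S)-drim-8(12)-en-11-yl]-5-(hydroxymethyl)-4,4-dimethoxycyclohexa-2,5-dien-1-one | C=C1CC[C@H]2C(C)(C)CCC[C@]2(C)[C@H]1CC1=CC(OC)(OC)C(CO)=CC1=O | intermediate
21 | (1S,6R)-1-[(5S,9S,10S)-drim-8(12)-en-11-yl]-4-(hydroxymethyl)-5,5-dimethoxy-7-oxabicyclo[4.1.0]hept-3-en-2-one | C=C1CC[C@H]2C(C)(C)CCC[C@]2(C)[C@H]1C[C@]12O[C@H]1C(OC)(OC)C(CO)=CC2=O | intermediate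
22 | (1S,6R)-1-[(5S,9S,10S)-drim-8(12)-en-11-yl]-4-(hydroxymethyl)-7-oxabicyclo[4.1.0]hept-3-ene-2,5-dione | C=C1CC[C@H]2C(C)(C)CCC[C@]2(C)[C@H]1C[C@]12O[C@H]1C(=O)C(CO)=CC2=O | intermediate
23 | (1S,5R,6S)-1-[(5S,9S,10S)-drim-8(12)-en-11-yl]-5-hydroxy-4-(hydroxymethyl)-7-oxabicyclo[4.1.0]hept-3-en-2-one | C=C1CC[C@H]2C(C)(C)CCC[C@]2(C)[C@H]1C[C@]12O[C@H]1[C@H](O)C(CO)=CC2=O | intermediate
24 | dimethyl 3-hydroxy-3-methylpentanedioate | COC(=O)CC(C)(O)CC(=O)OC | starting material
25 | (S)-3-hydroxy-5-methoxy-3-methyl-5-oxopentanoic acid | OC(=O)C[C@](C)(O)CC(=O)OC | intermediate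
26 | 1-tert-butyl 5-methyl (R)-3-hydroxy-3-methylpentanedioate | CC(C)(C)OC(=O)C[C@](C)(O)CC(=O)OC | intermediate
27 | 1-tert-butyl 5-[2-(trimethylsilyl)ethyl] (R)-3-hydroxy-3-methylpentanedioate | CC(C)(C)OC(=O)C[C@](C)(O)CC(=O)OCC[Si](C)(C)C | intermediate
28 | (S)-3-hydroxy-3-methyl-5-oxo-5-[2-(trimethylsilyl)ethoxy]pentanoic acid | OC(=O)C[C@](C)(O)CC(=O)OCC[Si](C)(C)C | intermediate
29 | 2-(trimethylsilyl)ethyl ester of target 30 | C=C1CC[C@H]2C(C)(C)CCC[C@]2(C)[C@H]1C[C@]12O[C@H]1[C@H](O)C(COC(=O)C[C@](C)(O)CC(=O)OCC[Si](C)(C)C)=CC2=O | intermediate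
30 | target CNP0158101.2 | C=C1CC[C@H]2C(C)(C)CCC[C@]2(C)[C@H]1C[C@]12O[C@H]1[C@H](O)C(COC(=O)C[C@](C)(O)CC(=O)O)=CC2=O | target

Total step count: 20. Longest linear sequence: 16 steps (steps 1–14, 19 and 20, from 1).

Steps most likely to fail

1. Step 7. The thermal [3,3] shift of the free dienol 14 must outrun its retro-ene (β-hydroxy-olefin) cleavage back to 11. The pericyclic ene closure needs an axial C6 oxygen syn to the C10 and C4 methyl groups, so closure of the C5-epimeric aldehyde may erode trans ring fusion. Fallback (stepwise ionic sequence of known reactions): setting out from 10 and 11, the allylboration alone (borinic ester, −78 °C) and work-up would give isolated 14. KH/18-crown-6 in THF (anionic oxy-Cope, 0 °C to rt) would then give isolated aldehyde 15, which is equilibrated at C5 with i-Pr2NEt. Me2AlCl in CH2Cl2 at −78 °C would close the configurationally fixed aldehyde by a Lewis-acid-promoted carbonyl-ene reaction, and the route is rejoined at 16. No new compound arises.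

2. Step 12. The peroxide may add to both faces of dienone 20 with little discrimination, because the nearest stereocentre (C9) is remote and the tartrate-bound peroxide may not differentiate the faces of this 2,5-disubstituted dienone. Fallback (auxiliary control in place of reagent control): setting out from 20, ketal exchange with threo-hydrobenzoin of the handedness required for the (1S,6R)-epoxide (PPTS, toluene, 60 °C, methanol removed) would give the C2-symmetric spiroketal dienone F1, whose phenyl groups shield one face. Epoxidation with t-BuOOH/DBU would give the spiroketal epoxide F2, and aqueous CF3CO2H would cleave the auxiliary and return to the route at 22.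

3. Step 14. Hydride may be delivered to the C2 carbonyl, to the face anti to the epoxide, or to both carbonyls, because the selectivity rests on an aluminium chelate that is not enforced covalently.

Further compounds
F0 | step 7 | none | none
F1 | step 12 | 2-[(5S,9S,10S)-drim-8(12)-en-11-yl]-5-(hydroxymethyl)cyclohexa-2,5-dien-1-one 4-spiroketal with threo-hydrobenzoin (one enantiomer; auxiliary stereocentres left unspecified in the SMILES of F1 and F2) | C=C1CC[C@H]2C(C)(C)CCC[C@]2(C)[C@H]1CC1=CC2(OC(c3ccccc3)C(c3ccccc3)O2)C(CO)=CC1=O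
F2 | step 12 | (1S,6R)-epoxide of F1 at the alkene bearing the drimenylmethyl group | C=C1CC[C@H]2C(C)(C)CCC[C@]2(C)[C@H]1C[C@]12O[C@H]1C1(OC(c3ccccc3)C(c3ccccc3)O1)C(CO)=CC2=O
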